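**Retrosynthetic overview**

1. Ring labels: ring A (resorcinol benzene) and ring C (pyranone) make up the chromone, ring B is the methoxylated benzene, ring D is the 2,2-dimethylpyran (chromene numbering O1, C2, C3, C4, C4a, C8a). The last disconnection is the MOM ether on O7.
2. Ring D is removed whole in one operation: the C3=C4 double bond (intramolecular Wittig ring closure) and the O1–C2 ether bond (oxa-Michael addition) lead back to a ring B salicylaldehyde and a four-carbon (2-methylallyl)phosphonium salt.
3. Enabling feature: O1 on C8a and C4 on C4a are ortho neighbours on ring B (a masked o-vanillin); C3 and C4 are both CH (the cis olefin that ylide plus aldehyde delivers); C2 is a quaternary gem-dimethyl carbon next to O1 (the beta-carbon of an isobutenylphosphonium acceptor).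
4. The salicylaldehyde arises by Suzuki–Miyaura union of C3 of ring C with ring B: 3-iodo-7-(methoxymethoxy)chromone plus the pinacol boronate of 5-bromo-o-vanillin.
5. Order of ring formation: ring C (enaminone iodocyclisation on ring A), then the ring C–ring B bond, then ring D last.

Key step: step 6

Remark: the target has no stereocentre; its only stereochemical element, the cis C3=C4 olefin of ring D, is enforced by the ring. All numbered starting materials are assumed to be catalogue chemicals.

**Step 1**
Reactants: 1 2,4-dihydroxyacetophenone; 2 chloromethyl methyl ether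
Product: 3 1-[2-hydroxy-4-(methoxymethoxy)phenyl]ethan-1-one
Conditions: MOMCl (1.1 equiv), K2CO3, acetone, 0 °C to rt
Reagents that add atoms: chloromethyl methyl ether (2), COCCl
Why: Williamson-type O-alkylation (MOM ether formation): the 2-hydroxyl is locked in a hydrogen bond to the acetyl carbonyl and is the less acidic one, so the weak base K2CO3 should deliver the 4-O-MOM ether selectively.

**Step 2**
Reactants: 3 1-[2-hydroxy-4-(methoxymethoxy)phenyl]ethan-1-one; 4 N,N-dimethylformamide dimethyl acetal
Product: 5 (E)-3-(dimethylamino)-1-[2-hydroxy-4-(methoxymethoxy)phenyl]prop-2-en-1-one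
Conditions: DMF-DMA (2 equiv), toluene, 95 °C
Reagents that add atoms: N,N-dimethylformamide dimethyl acetal (4), COC(OC)N(C)C
Why: Enaminone formation: the methyl ketone condenses with the amide acetal with loss of two molecules of methanol, and the E olefin is the thermodynamic product (no stereocentre).

**Step 3**
Reactants: 5 (E)-3-(dimethylamino)-1-[2-hydroxy-4-(methoxymethoxy)phenyl]prop-2-en-1-one; 6 iodine
Product: 7 3-iodo-7-(methoxymethoxy)-4H-chromen-4-one
Conditions: I2, pyridine, CHCl3, rt
Reagents that add atoms: iodine (6), II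
Why: Iodocyclisation of a 2-hydroxyaryl enaminone: iodine attacks the nucleophilic alpha-carbon, the phenol adds to the resulting iminium carbon to close ring C, and dimethylamine is eliminated, with pyridine buffering the acid so that the MOM ether should survive.

**Step 4**
Reactants: 8 5-bromo-2-hydroxy-3-methoxybenzaldehyde; 9 bis(pinacolato)diboron
Product: 10 2-hydroxy-3-methoxy-5-(4,4,5,5-tetramethyl-1,3,2-dioxaborolan-2-yl)benzaldehyde
Conditions: B2pin2, PdCl2(dppf) (cat.), KOAc, 1,4-dioxane, 90 °C
Reagents that add atoms: bis(pinacolato)diboron (9), CC1(C)OB(OC1(C)C)B1OC(C)(C)C(C)(C)O1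
Why: Miyaura borylation: zerovalent palladium inserts into the C–Br bond and acetate-assisted transmetalation from B2pin2 gives the aryl boronate, the weak base KOAc leaving the free phenol and the aldehyde untouched.

**Step 5**
Reactants: 7 3-iodo-7-(methoxymethoxy)-4H-chromen-4-one; 10 2-hydroxy-3-methoxy-5-(4,4,5,5-tetramethyl-1,3,2-dioxaborolan-2-yl)benzaldehyde
Product: 11 2-hydroxy-3-methoxy-5-[7-(methoxymethoxy)-4-oxo-4H-chromen-3-yl]benzaldehyde
Conditions: Pd(PPh3)4 (cat.), Na2CO3 (3 equiv), DME/H2O, 80 °C
Reagents that add atoms: none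
Why: Suzuki–Miyaura cross-coupling: the C3–I bond of the iodochromone is an activated alpha-iodoenone that should undergo fast oxidative addition to zerovalent palladium, the boronate transmetalates under carbonate activation, and the mild base keeps ring C closed.

**Step 6**
Reactants: 11 2-hydroxy-3-methoxy-5-[7-(methoxymethoxy)-4-oxo-4H-chromen-3-yl]benzaldehyde; 12 (2-methylallyl)triphenylphosphonium chloride
Product: 16 3-(8-methoxy-2,2-dimethyl-2H-chromen-6-yl)-7-(methoxymethoxy)-4H-chromen-4-one, via sodium phenoxide 13 (not isolated), via isobutenylphosphonium salt 14 (not isolated), via phosphonium ylide 15 (not isolated)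
Conditions: NaH (1.0 equiv), DMF, 0 °C; then 12 (1.5 equiv), 90 °C
Reagents that add atoms: (2-methylallyl)triphenylphosphonium chloride (12), CC(=C)C[P+](c1ccccc1)(c1ccccc1)c1ccccc1.[Cl-]
Why: NaH turns the ring B phenol into sodium phenoxide 13, the phenoxide/phenol pair shifts the double bond of the allylic salt 12 into conjugation with phosphorus (salt 14), the phenoxide oxygen adds to the beta-carbon of 14 (oxa-Michael addition, forming the O1–C2 bond at the gem-dimethyl carbon) to give the non-stabilised ylide 15, and the ylide carbon C3 then attacks the ortho formyl carbon C4 and collapses through an oxaphosphetane to the C3=C4 double bond and Ph3P=O. The closest known reaction type is the tandem oxa-Michael addition/intramolecular Wittig olefination by which salicylaldehyde phenoxides and vinyl- or allylphosphonium salts give 2H-chromenes (the annulation that uses the Schweizer reagent). Ring D is closed in the olefination event by a 6-exo-trig attack of the tethered ylide carbon on the aldehyde, and the six-membered ring allows only the cis olefin; no stereocentre is formed. The step needs site selectivity for the ring B oxygen and for the formyl group over the ring C carbonyl and C2: the 7-hydroxyl is masked as its MOM ether, the ylide is born only on the oxygen ortho to the aldehyde so that the intramolecular olefination should outrun any attack on the remote vinylogous-ester-type pyranone, and sodium phenoxide is too weak a nucleophile to open ring C. The Michael addition to the hindered beta,beta-dimethyl acceptor is reversible and is drawn forward by the irreversible loss of Ph3P=O (Curtin–Hammett situation), while intermolecular olefination by the transient allylic ylide is held back because the aldehyde is deactivated by its ortho phenoxide and only a weak base is present.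

**Step 7**
Reactants: 16 3-(8-methoxy-2,2-dimethyl-2H-chromen-6-yl)-7-(methoxymethoxy)-4H-chromen-4-one
Product: 17 7-hydroxy-3-(8-methoxy-2,2-dimethyl-2H-chromen-6-yl)-4H-chromen-4-one
Conditions: conc. HCl (cat.), MeOH, 45 °C
Reagents that add atoms: none
Why: Acid-catalysed acetal exchange (methanolysis of the MOM ether) frees the 7-hydroxyl, while the chromone and the styrene-type olefin of ring D should tolerate dilute acid at this temperature.

**Compound list**

1 | 2,4-dihydroxyacetophenone | CC(=O)c1ccc(O)cc1O | starting material
2 | chloromethyl methyl ether | COCCl | starting material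
3 | 1-[2-hydroxy-4-(methoxymethoxy)phenyl]ethan-1-one | CC(=O)c1ccc(OCOC)cc1O | intermediate
4 | N,N-dimethylformamide dimethyl acetal | COC(OC)N(C)C | starting material
5 | (E)-3-(dimethylamino)-1-[2-hydroxy-4-(methoxymethoxy)phenyl]prop-2-en-1-one | CN(C)/C=C/C(=O)c1ccc(OCOC)cc1O | intermediate
6 | iodine | II | starting material
7 | 3-iodo-7-(methoxymethoxy)-4H-chromen-4-one | O=c1c(I)coc2cc(OCOC)ccc12 | intermediate
8 | 5-bromo-2-hydroxy-3-methoxybenzaldehyde | COc1cc(Br)cc(C=O)c1O | starting material
9 | bis(pinacolato)diboron | CC1(C)OB(OC1(C)C)B1OC(C)(C)C(C)(C)O1 | starting material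
10 | 2-hydroxy-3-methoxy-5-(4,4,5,5-tetramethyl-1,3,2-dioxaborolan-2-yl)benzaldehyde | COc1cc(B2OC(C)(C)C(C)(C)O2)cc(C=O)c1O | intermediate
11 | 2-hydroxy-3-methoxy-5-[7-(methoxymethoxy)-4-oxo-4H-chromen-3-yl]benzaldehyde | COc1cc(-c2coc3cc(OCOC)ccc3c2=O)cc(C=O)c1O | intermediate
12 | (2-methylallyl)triphenylphosphonium chloride | CC(=C)C[P+](c1ccccc1)(c1ccccc1)c1ccccc1.[Cl-] | starting material
13 | sodium 2-formyl-6-methoxy-4-[7-(methoxymethoxy)-4-oxo-4H-chromen-3-yl]phenolate | COc1cc(-c2coc3cc(OCOC)ccc3c2=O)cc(C=O)c1[O-].[Na+] | intermediate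
14 | (2-methylprop-1-en-1-yl)triphenylphosphonium chloride | CC(C)=C[P+](c1ccccc1)(c1ccccc1)c1ccccc1.[Cl-] | intermediate
15 | 2-methoxy-6-formyl-4-[7-(methoxymethoxy)-4-oxo-4H-chromen-3-yl]phenyl ether of 2-methyl-1-(triphenylphosphoranylidene)propan-2-ol (ylide) | COc1cc(-c2coc3cc(OCOC)ccc3c2=O)cc(C=O)c1OC(C)(C)C=P(c1ccccc1)(c1ccccc1)c1ccccc1 | intermediate
16 | 3-(8-methoxy-2,2-dimethyl-2H-chromen-6-yl)-7-(methoxymethoxy)-4H-chromen-4-one | COc1cc(-c2coc3cc(OCOC)ccc3c2=O)cc2c1OC(C)(C)C=C2 | intermediate
17 | 7-hydroxy-3-(8-methoxy-2,2-dimethyl-2H-chromen-6-yl)-4H-chromen-4-one | COc1cc(-c2coc3cc(O)ccc3c2=O)cc2c1OC(C)(C)C=C2 | target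

**Totals and risks**

Total step count: 7. Longest linear sequence: 6 steps (steps 1, 2, 3, 5, 6, 7); step 4 is a one-step branch.

Steps most likely to fail:

1. **Step 6.** The conjugate addition of the doubly ortho-substituted phenoxide to the beta,beta-dimethyl acceptor may be too unfavourable. The allylic ylide would then be consumed by intermolecular olefination, or the phenol would be returned unchanged. Fallback, from 11 back to 16, closing the same C3=C4 bond by olefin metathesis:
   - The phenol of 11 would be O-alkylated with 3-chloro-3-methylbut-1-yne (CuCl2·2H2O cat., DBU, MeCN, 0 °C) to give 3-[3-formyl-5-methoxy-4-[(2-methylbut-3-yn-2-yl)oxy]phenyl]-7-(methoxymethoxy)-4H-chromen-4-one F1. Both ortho positions and the para position of this aryl ether are substituted, so neither it nor the later allyl ether can enter a Claisen pathway.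
   - Semihydrogenation (H2, Lindlar catalyst, that is Pd/CaCO3 poisoned with Pb(OAc)2, quinoline, EtOAc, rt) should give 3-[3-formyl-5-methoxy-4-[(2-methylbut-3-en-2-yl)oxy]phenyl]-7-(methoxymethoxy)-4H-chromen-4-one F2.
   - Wittig methylenation of the formyl group (methyltriphenylphosphonium bromide, KN(SiMe3)2, THF, −78 to 0 °C, where the aldehyde should react well before the pyranone) would give 3-[3-ethenyl-5-methoxy-4-[(2-methylbut-3-en-2-yl)oxy]phenyl]-7-(methoxymethoxy)-4H-chromen-4-one F3.
   - Ring-closing olefin metathesis (second-generation Grubbs catalyst RuCl2(=CHPh)(PCy3)(H2IMes), CH2Cl2, 40 °C) should close ring D with loss of ethene and return to 16.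

2. **Step 5.** The boronate carries a para phenoxide under the basic aqueous conditions and may lose boron by protodeboronation. The salicylaldehyde unit may also bind palladium, and hydroxide may open ring C. Fallback, from 8 back to 16, with ring D built before the coupling so that the boron partner has neither a free phenol nor an aldehyde:
   - 8 would be annulated with 12 under the conditions of step 6 (NaH, DMF, 0 °C, then 90 °C) through sodium 4-bromo-2-formyl-6-methoxyphenolate F4 and the ylide 5-bromo-3-methoxy-2-{[2-methyl-1-(triphenylphosphoranylidene)propan-2-yl]oxy}benzaldehyde F5, neither isolated, to give 6-bromo-8-methoxy-2,2-dimethyl-2H-chromene F6.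
   - Miyaura borylation with 9 (PdCl2(dppf), KOAc, 1,4-dioxane, 90 °C) would give 2-(8-methoxy-2,2-dimethyl-2H-chromen-6-yl)-4,4,5,5-tetramethyl-1,3,2-dioxaborolane F7.
   - Suzuki–Miyaura coupling of F7 with 7 (Pd(PPh3)4, Na2CO3, DME/H2O, 80 °C) should give 16 directly; step 7 then follows.

3. **Step 4.** Oxidative addition into the electron-rich C–Br bond para to a phenol may be slow, so that reductive loss of bromine or catalyst deactivation by the chelating salicylaldehyde competes. Fallback, from 7 back to 11, bringing in boron with a purchased reagent and the formyl group afterwards: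
   - 7 would be coupled with commercial 2-methoxy-4-(4,4,5,5-tetramethyl-1,3,2-dioxaborolan-2-yl)phenol (Pd(PPh3)4, Na2CO3, DME/H2O, 80 °C) to give 3-(4-hydroxy-3-methoxyphenyl)-7-(methoxymethoxy)-4H-chromen-4-one F8.
   - Casnati–Skattebøl ortho-formylation (MgCl2, Et3N, paraformaldehyde, MeCN, reflux) should place the formyl group at the only free position ortho to the phenol and give 11.

**Further compounds**

F1 | step 6 | 3-[3-formyl-5-methoxy-4-[(2-methylbut-3-yn-2-yl)oxy]phenyl]-7-(methoxymethoxy)-4H-chromen-4-one | COc1cc(-c2coc3cc(OCOC)ccc3c2=O)cc(C=O)c1OC(C)(C)C#C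
F2 | step 6 | 3-[3-formyl-5-methoxy-4-[(2-methylbut-3-en-2-yl)oxy]phenyl]-7-(methoxymethoxy)-4H-chromen-4-one | COc1cc(-c2coc3cc(OCOC)ccc3c2=O)cc(C=O)c1OC(C)(C)C=C
F3 | step 6 | 3-[3-ethenyl-5-methoxy-4-[(2-methylbut-3-en-2-yl)oxy]phenyl]-7-(methoxymethoxy)-4H-chromen-4-one | COc1cc(-c2coc3cc(OCOC)ccc3c2=O)cc(C=C)c1OC(C)(C)C=C
F4 | step 5 | sodium 4-bromo-2-formyl-6-methoxyphenolate | COc1cc(Br)cc(C=O)c1[O-].[Na+]
F5 | step 5 | 5-bromo-3-methoxy-2-{[2-methyl-1-(triphenylphosphoranylidene)propan-2-yl]oxy}benzaldehyde | COc1cc(Br)cc(C=O)c1OC(C)(C)C=P(c1ccccc1)(c1ccccc1)c1ccccc1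
F6 | step 5 | 6-bromo-8-methoxy-2,2-dimethyl-2H-chromene | COc1cc(Br)cc2c1OC(C)(C)C=C2
F7 | step 5 | 2-(8-methoxy-2,2-dimethyl-2H-chromen-6-yl)-4,4,5,5-tetramethyl-1,3,2-dioxaborolane | COc1cc(B2OC(C)(C)C(C)(C)O2)cc2c1OC(C)(C)C=C2
F8 | step 4 | 3-(4-hydroxy-3-methoxyphenyl)-7-(methoxymethoxy)-4H-chromen-4-one | COc1cc(-c2coc3cc(OCOC)ccc3c2=O)ccc1O
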